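The two silyl and two benzyl ethers come off last. Before that, the bond between flavanone C2 and chroman C6 is cut to 7-benzyloxychromone and a chroman-6-boronic acid, which are joined by a ligand-controlled asymmetric conjugate addition (sets 2S).
The boron replaces an aryl bromide. The trans-3,4-diol comes from anti hydrolysis at C4 (sets 4S) of the (3R,4R)-epoxide, made by Jacobsen–Katsuki epoxidation of 8-benzyloxy-6-bromo-2,2-dimethyl-2H-chromene (sets 3R).
The plan rests on this feature: the gem-dimethylpyran ring (O1, C2, C3, C4, C4a, C8a) is fused to the benzene ring at C4a–C8a, and O1 on C8a sits next to the oxygen-bearing C8. The matching aryl 1,1-dimethylpropargyl ether therefore has only the future C4a as a free ortho carbon, and one thermal cascade forms both C4a–C4 and O1–C2.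
Ring order: the benzene rings and the pyranone ring are bought. The pyran ring is the only ring built (step 3), and the oxirane of step 4 is opened again in step 5.

Key step: step 3

Assumption: the Pd(OCOCF3)2/t-BuPyOx catalyst is taken to attack chromones from the same face as 3-substituted cyclohexenones, where the (S)-ligand gives the (R)-β-carbon; that face gives a (2R)-flavanone, so the (R)-ligand is specified for (2S).

Step 1
Reactants: 1 2-(benzyloxy)phenol
Product: 2 2-(benzyloxy)-4-bromophenol
Conditions: NBS, MeCN, 0 °C, dark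
Reagents that add atoms: N-bromosuccinimide, O=C1CCC(=O)N1Br
Why: Electrophilic aromatic bromination, in which the free hydroxyl is the strongest director of 1 and NBS in polar MeCN attacks its unhindered para carbon, placing bromine on the future C6 of the chroman.

Step 2
Reactants: 2 2-(benzyloxy)-4-bromophenol; 3 3-chloro-3-methylbut-1-yne
Product: 4 2-(benzyloxy)-4-bromo-1-[(2-methylbut-3-yn-2-yl)oxy]benzene
Conditions: DBU, CuCl2·2H2O (cat), MeCN, 0 °C to rt
Reagents that add atoms: none
Why: Copper-catalysed O-propargylation of a phenol by a tertiary propargylic chloride, in which DBU forms the phenoxide and the copper acetylide of 3 ionises to an allenylidene-type electrophile that is captured at the tertiary carbon, so the hindered aryl–O–CMe2 bond forms at low temperature without elimination to the enyne.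

Step 3
Reactants: 4 2-(benzyloxy)-4-bromo-1-[(2-methylbut-3-yn-2-yl)oxy]benzene
Product: 8 8-(benzyloxy)-6-bromo-2,2-dimethyl-2H-chromene, via allenyl cyclohexadienone 5 (not isolated), via ortho-allenylphenol 6 (not isolated), via ortho-quinone methide 7 (not isolated)
Conditions: N,N-diethylaniline, 190 °C, Ar
Reagents that add atoms: none
Why: This is the aromatic propargyl Claisen rearrangement followed by a pericyclic cascade, the standard thermal route from aryl 1,1-dimethylpropargyl ethers to 2,2-dimethyl-2H-chromenes. A [3,3]-sigmatropic shift cleaves O–CMe2 and joins the alkyne terminus to the free ortho carbon (bond C4a–C4) to give dienone 5, which enolises to phenol 6, and a 1,5-hydrogen shift from O–H to the central allene carbon then gives the (Z)-ortho-quinone methide 7. The pyran ring is closed by a thermal disrotatory oxa-6π electrocyclisation of the 1-oxatriene unit of 7, which forms O1–C2 and restores the aromatic ring. No stereocentre remains in 8, because the sp3 carbon of 5 is lost on enolisation, so no stereocontrol is required. The step needs ortho regioselectivity, and it has it because one ortho carbon of 4 carries OBn and the para carbon carries Br, so a shift to the blocked ortho carbon gives a dienone that can neither enolise nor pass the chain on to the para position and can only revert. The gem-dimethyl group speeds both the [3,3] shift and the ring closure, and the absence of strong base or fluoride keeps 6 from the phenoxide 5-exo attack on the allene that would lead to a 2-isopropylbenzofuran.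

Step 4
Reactants: 8 8-(benzyloxy)-6-bromo-2,2-dimethyl-2H-chromene
Product: 9 (1aR,7bR)-4-(benzyloxy)-6-bromo-2,2-dimethyl-1a,7b-dihydro-2H-oxireno[2,3-c]chromene, the (3R,4R)-3,4-epoxychroman
Conditions: (R,R)-[N,N'-bis(3,5-di-tert-butylsalicylidene)-1,2-cyclohexanediaminato]manganese chloride (4 mol %), 4-phenylpyridine N-oxide (cat), aq NaOCl (pH 11.3 buffer), CH2Cl2, 0 °C
Reagents that add atoms: sodium hypochlorite, [Na+].[O-]Cl
Why: Jacobsen–Katsuki epoxidation, for which cis-disubstituted aryl-conjugated 2,2-dimethylchromenes are the best substrate class, and side-on approach of the alkene to the oxomanganese species formed from the (R,R)-complex puts oxygen on the face that makes both C3 and C4 R.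

Step 5
Reactants: 9 (3R,4R)-epoxide
Product: 10 (3R,4S)-8-(benzyloxy)-6-bromo-2,2-dimethylchromane-3,4-diol (trans)
Conditions: aq H2SO4 (1 mol/L), THF, 0 °C to rt; recrystallisation
Reagents that add atoms: water, O
Why: Acid-catalysed epoxide hydrolysis, in which water attacks the protonated oxirane at benzylic C4 (C3 is neopentyl-like next to CMe2) anti to the leaving oxygen, so C4 is inverted to S while C3 keeps its C–O bond and stays R, and the inductively withdrawing Br and OBn groups meta to C4a hold back a free cation.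

Step 6
Reactants: 10 (3R,4S)-trans-diol
Product: 11 (3R,4S)-8-(benzyloxy)-6-bromo-3,4-bis[(tert-butyldimethylsilyl)oxy]-2,2-dimethylchromane
Conditions: TBSOTf, 2,6-lutidine, CH2Cl2, 0 °C to rt
Reagents that add atoms: tert-butyldimethylsilyl triflate, CC(C)(C)[Si](C)(C)OS(=O)(=O)C(F)(F)F
Why: Silyl ether formation with the triflate, which is reactive enough for the hindered C3 hydroxyl, removes the acidic protons before the lithiation of step 7 and shields the benzylic alcohol from β-hydride oxidation by divalent palladium in step 9, without touching either stereocentre.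

Step 7
Reactants: 11 bis-silyl ether bromide
Product: 14 [(3R,4S)-8-(benzyloxy)-3,4-bis[(tert-butyldimethylsilyl)oxy]-2,2-dimethylchroman-6-yl]boronic acid, via aryllithium 12 (not isolated), via lithium aryltriisopropoxyborate 13 (not isolated)
Conditions: n-BuLi, THF, −78 °C; B(OiPr)3, −78 °C to rt; dilute aq HCl to pH 5, 0 °C
Reagents that add atoms: triisopropyl borate, CC(C)OB(OC(C)C)OC(C)C; water, O
Why: Bromine–lithium exchange followed by electrophilic borylation, in which exchange at −78 °C outruns deprotonation of the benzyl ether, aryllithium 12 adds to the borate to give ate complex 13, and mild hydrolysis frees the boronic acid that the conjugate addition needs in place of a sluggish pinacol ester.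

Step 8
Reactants: 15 7-hydroxy-4H-chromen-4-one
Product: 16 7-(benzyloxy)-4H-chromen-4-one
Conditions: BnBr, K2CO3, acetone, reflux
Reagents that add atoms: benzyl bromide, BrCc1ccccc1
Why: Williamson ether synthesis, in which the acidic 7-hydroxyl (vinylogous to the pyranone carbonyl) is alkylated under carbonate conditions too mild to open the pyranone ring.

Step 9
Reactants: 14 chroman-6-boronic acid; 16 7-(benzyloxy)-4H-chromen-4-one
Product: 17 (2S)-7-(benzyloxy)-2-[(3R,4S)-8-(benzyloxy)-3,4-bis[(tert-butyldimethylsilyl)oxy]-2,2-dimethylchroman-6-yl]chroman-4-one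
Conditions: Pd(OCOCF3)2 (10 mol %), (R)-4-tert-butyl-2-(pyridin-2-yl)-4,5-dihydrooxazole (12 mol %), NH4PF6 (30 mol %), H2O (5 equiv), ClCH2CH2Cl, 60 °C
Reagents that add atoms: none
Why: Palladium-catalysed asymmetric conjugate addition of an arylboronic acid to a chromone with a cationic divalent palladium pyridine-oxazoline catalyst, in which transmetalation, enantiodetermining insertion of the C2=C3 bond into the aryl–Pd bond and protonolysis of the palladium enolate form the C2–aryl bond, the tert-butyl group of the (R)-ligand steering the aryl group to the face that gives 2S while the remote C3 and C4 centres of the chroman play no part.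

Step 10
Reactants: 17 bis-silyl dibenzyl flavanone
Product: 18 (2S)-7-(benzyloxy)-2-[(3R,4S)-8-(benzyloxy)-3,4-dihydroxy-2,2-dimethylchroman-6-yl]chroman-4-one
Conditions: HF·pyridine, pyridine, THF, 0 °C to rt
Reagents that add atoms: none
Why: Fluoride-induced desilylation in a pyridine-buffered medium avoids both the base-induced retro-oxa-Michael opening that would racemise flavanone C2 and the strong acid that would ionise the C4–O bond.

Step 11
Reactants: 18 dibenzyl diol
Product: 19 (2S)-7-hydroxy-2-[(3R,4S)-3,4,8-trihydroxy-2,2-dimethylchroman-6-yl]chroman-4-one (target)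
Conditions: H2 (1 atm), 10% Pd/C, EtOAc–THF, rt, stopped after two equivalents of H2
Reagents that add atoms: none
Why: Catalytic hydrogenolysis of the two primary benzyl aryl ethers under neutral conditions in non-nucleophilic solvents is much faster than cleavage of the secondary benzylic C4–OH or of the cyclic C2–O1 bond of the flavanone, so no stereocentre is touched.

Compound list
1 | 2-(benzyloxy)phenol | Oc1ccccc1OCc1ccccc1 | starting material
2 | 2-(benzyloxy)-4-bromophenol | Oc1ccc(Br)cc1OCc1ccccc1 | intermediate
3 | 3-chloro-3-methylbut-1-yne | C#CC(C)(C)Cl | starting material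
4 | 2-(benzyloxy)-4-bromo-1-[(2-methylbut-3-yn-2-yl)oxy]benzene | C#CC(C)(C)Oc1ccc(Br)cc1OCc1ccccc1 | intermediate
5 | 2-(benzyloxy)-4-bromo-6-(3-methylbuta-1,2-dien-1-yl)cyclohexa-2,4-dien-1-one | CC(C)=C=CC1C=C(Br)C=C(OCc2ccccc2)C1=O | intermediate
6 | 2-(benzyloxy)-4-bromo-6-(3-methylbuta-1,2-dien-1-yl)phenol | CC(C)=C=Cc1cc(Br)cc(OCc2ccccc2)c1O | intermediate
7 | (6Z)-2-(benzyloxy)-4-bromo-6-(3-methylbut-2-en-1-ylidene)cyclohexa-2,4-dien-1-one | CC(C)=C/C=C1/C=C(Br)C=C(OCc2ccccc2)C1=O | intermediate
8 | 8-(benzyloxy)-6-bromo-2,2-dimethyl-2H-chromene | CC1(C)C=Cc2cc(Br)cc(OCc3ccccc3)c2O1 | intermediate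
9 | (1aR,7bR)-4-(benzyloxy)-6-bromo-2,2-dimethyl-1a,7b-dihydro-2H-oxireno[2,3-c]chromene | CC1(C)Oc2c(OCc3ccccc3)cc(Br)cc2[C@H]2O[C@@H]12 | intermediate
10 | (3R,4S)-8-(benzyloxy)-6-bromo-2,2-dimethylchromane-3,4-diol | CC1(C)Oc2c(OCc3ccccc3)cc(Br)cc2[C@H](O)[C@H]1O | intermediate
11 | (3R,4S)-8-(benzyloxy)-6-bromo-3,4-bis[(tert-butyldimethylsilyl)oxy]-2,2-dimethylchromane | CC1(C)Oc2c(OCc3ccccc3)cc(Br)cc2[C@H](O[Si](C)(C)C(C)(C)C)[C@H]1O[Si](C)(C)C(C)(C)C | intermediate
12 | [(3R,4S)-8-(benzyloxy)-3,4-bis[(tert-butyldimethylsilyl)oxy]-2,2-dimethylchroman-6-yl]lithium | CC1(C)Oc2c(OCc3ccccc3)cc([Li])cc2[C@H](O[Si](C)(C)C(C)(C)C)[C@H]1O[Si](C)(C)C(C)(C)C | intermediate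
13 | lithium [(3R,4S)-8-(benzyloxy)-3,4-bis[(tert-butyldimethylsilyl)oxy]-2,2-dimethylchroman-6-yl]triisopropoxyborate | CC1(C)Oc2c(OCc3ccccc3)cc([B-](OC(C)C)(OC(C)C)OC(C)C)cc2[C@H](O[Si](C)(C)C(C)(C)C)[C@H]1O[Si](C)(C)C(C)(C)C.[Li+] | intermediate
14 | [(3R,4S)-8-(benzyloxy)-3,4-bis[(tert-butyldimethylsilyl)oxy]-2,2-dimethylchroman-6-yl]boronic acid | CC1(C)Oc2c(OCc3ccccc3)cc(B(O)O)cc2[C@H](O[Si](C)(C)C(C)(C)C)[C@H]1O[Si](C)(C)C(C)(C)C | intermediate
15 | 7-hydroxy-4H-chromen-4-one | O=c1ccoc2cc(O)ccc12 | starting material
16 | 7-(benzyloxy)-4H-chromen-4-one | O=c1ccoc2cc(OCc3ccccc3)ccc12 | intermediate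
17 | (2S)-7-(benzyloxy)-2-[(3R,4S)-8-(benzyloxy)-3,4-bis[(tert-butyldimethylsilyl)oxy]-2,2-dimethylchroman-6-yl]chroman-4-one | CC1(C)Oc2c(OCc3ccccc3)cc([C@@H]3CC(=O)c4ccc(OCc5ccccc5)cc4O3)cc2[C@H](O[Si](C)(C)C(C)(C)C)[C@H]1O[Si](C)(C)C(C)(C)C | intermediate
18 | (2S)-7-(benzyloxy)-2-[(3R,4S)-8-(benzyloxy)-3,4-dihydroxy-2,2-dimethylchroman-6-yl]chroman-4-one | CC1(C)Oc2c(OCc3ccccc3)cc([C@@H]3CC(=O)c4ccc(OCc5ccccc5)cc4O3)cc2[C@H](O)[C@H]1O | intermediate
19 | (2S)-7-hydroxy-2-[(3R,4S)-3,4,8-trihydroxy-2,2-dimethylchroman-6-yl]chroman-4-one | CC1(C)Oc2c(O)cc([C@@H]3CC(=O)c4ccc(O)cc4O3)cc2[C@H](O)[C@H]1O | target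

Total step count: 11. Longest linear sequence: 10 (steps 1–7 and 9–11; step 8 is the side branch).

Steps most likely to fail

**Step 9.** The 7-alkoxy group lowers the electrophilicity of the chromone. Insertion may therefore lag behind protodeboronation and homocoupling of the electron-rich boronic acid. A para-alkoxy aryl group may also weaken the facial discrimination of the catalyst.

The fallback sets out from 11 and returns at 17.
- Bromine–lithium exchange (n-BuLi, THF, −78 °C) and a DMF quench should give the aldehyde (3R,4S)-8-(benzyloxy)-3,4-bis[(tert-butyldimethylsilyl)oxy]-2,2-dimethylchromane-6-carbaldehyde F1.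
- Claisen–Schmidt condensation with commercial 1-[4-(benzyloxy)-2-hydroxyphenyl]ethanone (CC(=O)c1ccc(OCc2ccccc2)cc1O; KOH, EtOH, rt) should give the (E)-2'-hydroxychalcone F2.
- Oxa-Michael ring closure (NaOAc, EtOH, reflux) should give 17 together with the (2R)-epimer of 17 F3.
- Because C3 and C4 are already fixed, these two are diastereomers and can be separated on silica gel. F3 is returned to the same conditions, where it re-equilibrates through F2.

**Step 11.** Over-reduction on the metal surface is the concern. It could take the form of hydrogenolysis of the benzylic C4–O bond, reductive opening of the pyranone ring at C2–O1, or reduction of the carbonyl group.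

The fallback sets out from 17 and returns at 19, with the last two operations in reverse order.
- Hydrogenolysis (H2, 10% Pd/C, EtOAc–THF) is run while C3 and C4 still carry their bulky silyl ethers, which keep the C4 benzylic carbon away from the catalyst. It should give the bis-silyl diphenol (2S)-2-[(3R,4S)-3,4-bis[(tert-butyldimethylsilyl)oxy]-8-hydroxy-2,2-dimethylchroman-6-yl]-7-hydroxychroman-4-one F4.
- Buffered HF·pyridine in THF then frees the diol as 19.

**Step 5.** Partial ionisation of the protonated epoxide to a C4 cation stabilised by O1 would erode the anti selectivity of water attack. C3, and with it the enantiomeric series, would not be affected.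

The fallback sets out from 9 and returns at 10. It sets C4 by reduction instead of by substitution.
- The crude hydrolysate, 10 mixed with the cis-diol (3R,4R)-8-(benzyloxy)-6-bromo-2,2-dimethylchromane-3,4-diol F5, is not separated.
- It is oxidised at the less hindered benzylic hydroxyl (2-iodoxybenzoic acid, DMSO, rt) to the ketol (3S)-8-(benzyloxy)-6-bromo-3-hydroxy-2,2-dimethylchroman-4-one F6. The geometry at C3 is unchanged, and the descriptor changes only through the priority rules.
- Hydroxyl-directed reduction (Me4NBH(OAc)3, MeCN–AcOH, −20 °C) delivers hydride from the face of the C3–O–B link, so the new C4 hydroxyl should end up trans, giving 10.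

Further compounds
F1 | step 9 | (3R,4S)-8-(benzyloxy)-3,4-bis[(tert-butyldimethylsilyl)oxy]-2,2-dimethylchromane-6-carbaldehyde | CC1(C)Oc2c(OCc3ccccc3)cc(C=O)cc2[C@H](O[Si](C)(C)C(C)(C)C)[C@H]1O[Si](C)(C)C(C)(C)C
F2 | step 9 | (E)-1-[4-(benzyloxy)-2-hydroxyphenyl]-3-[(3R,4S)-8-(benzyloxy)-3,4-bis[(tert-butyldimethylsilyl)oxy]-2,2-dimethylchroman-6-yl]prop-2-en-1-one | CC1(C)Oc2c(OCc3ccccc3)cc(/C=C/C(=O)c3ccc(OCc4ccccc4)cc3O)cc2[C@H](O[Si](C)(C)C(C)(C)C)[C@H]1O[Si](C)(C)C(C)(C)C
F3 | step 9 | (2R)-7-(benzyloxy)-2-[(3R,4S)-8-(benzyloxy)-3,4-bis[(tert-butyldimethylsilyl)oxy]-2,2-dimethylchroman-6-yl]chroman-4-one | CC1(C)Oc2c(OCc3ccccc3)cc([C@H]3CC(=O)c4ccc(OCc5ccccc5)cc4O3)cc2[C@H](O[Si](C)(C)C(C)(C)C)[C@H]1O[Si](C)(C)C(C)(C)C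
F4 | step 11 | (2S)-2-[(3R,4S)-3,4-bis[(tert-butyldimethylsilyl)oxy]-8-hydroxy-2,2-dimethylchroman-6-yl]-7-hydroxychroman-4-one | CC1(C)Oc2c(O)cc([C@@H]3CC(=O)c4ccc(O)cc4O3)cc2[C@H](O[Si](C)(C)C(C)(C)C)[C@H]1O[Si](C)(C)C(C)(C)C
F5 | step 5 | (3R,4R)-8-(benzyloxy)-6-bromo-2,2-dimethylchromane-3,4-diol | CC1(C)Oc2c(OCc3ccccc3)cc(Br)cc2[C@@H](O)[C@H]1O
F6 | step 5 | (3S)-8-(benzyloxy)-6-bromo-3-hydroxy-2,2-dimethylchroman-4-one | CC1(C)Oc2c(OCc3ccccc3)cc(Br)cc2C(=O)[C@H]1O
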